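**Strategy**

Ring A of the target is a benzene with oxygen on C1 and C3 and the 10-phenyldecyl chain on C5. This 1,3,5 pattern is cut at C1–C2 and C3–C4: C2 and C3 (with its methoxy group) come from methoxyacetylene, and C1, C4, C5 and C6 from a 3-alkylcyclobutenone whose carbonyl carbon becomes the oxygen-bearing C1. One thermal cascade of the two partners builds ring A with all three substituents in their final positions and leaves one free phenol, which is methylated at the end. The precursor, 3-(10-phenyldecyl)cyclobut-2-en-1-one, already carries the complete chain and ring B on C3 of the four-membered ring.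

Key step: step 6

Remark on the chemistry: the target has no stereocentre and no stereogenic double bond, so no configuration has to be controlled. Ring A is numbered C1 (oxygen derived from the cyclobutenone carbonyl), C2, C3 (OMe), C4, C5 (chain), C6; ring B is the terminal phenyl. Methoxyacetylene is assumed not to be a catalogue item and is therefore made in step 5.

**Route**

Step 1
Reactants: 1 1,10-dibromodecane; 2 phenylmagnesium bromide
Product: 3 (10-bromodecyl)benzene
Conditions: 1 (3 equiv), Li2CuCl4 (3 mol%), THF, 0 → 25 °C; excess 1 recovered by vacuum distillation
Reagents that add atoms: none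
Why: Kochi-type copper-catalysed cross-coupling of an aryl Grignard reagent with a primary alkyl bromide, in which the threefold excess of the dibromide keeps the second C–Br bond from coupling.

Step 2
Reactants: 3 (10-bromodecyl)benzene
Product: 4 12-phenyldodec-1-yne
Conditions: LiC≡CH·H2NCH2CH2NH2 (1.5 equiv), DMSO, 15 → 25 °C
Reagents that add atoms: lithium acetylide–ethylenediamine complex, [Li]C#C.NCCN
Why: SN2 alkylation of lithium acetylide by an unhindered primary bromide in a dipolar aprotic solvent, a standard terminal-alkyne synthesis that ring B tolerates.

Step 3
Reactants: 4 12-phenyldodec-1-yne; 5 trichloroacetyl chloride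
Product: 7 4,4-dichloro-3-(10-phenyldecyl)cyclobut-2-en-1-one, via dichloroketene 6 (not isolated)
Conditions: Zn–Cu couple, 5 (2 equiv, slow addition), Et2O–DME, 25 °C
Reagents that add atoms: none
Why: Zinc dechlorination of 5 gives dichloroketene 6, which undergoes a regioselective thermal ketene–alkyne [2+2] cycloaddition in which the ketene carbonyl carbon bonds to the terminal alkyne carbon, so the chain ends on C3 of the cyclobutenone, while DME ties up ZnCl2 and limits ketene polymerisation.

Step 4
Reactants: 7 4,4-dichloro-3-(10-phenyldecyl)cyclobut-2-en-1-one
Product: 8 3-(10-phenyldecyl)cyclobut-2-en-1-one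
Conditions: Zn dust, AcOH, TMEDA, EtOH, 0 → 25 °C
Reagents that add atoms: none
Why: Reductive dechlorination of an α,α-dichloro ketone by zinc under AcOH/TMEDA buffering removes both chlorines through zinc enolates without reducing the enone or opening the four-membered ring.

Step 5
Reactants: 9 chloroacetaldehyde dimethyl acetal
Product: 11 methoxyacetylene, via sodium methoxyacetylide 10 (not isolated)
Conditions: NaNH2 (3.2 equiv), liq. NH3, −33 °C; NH3 evaporated under N2; sat. aq. NaCl, −70 °C, then distilled into toluene at −78 °C and kept as a cold solution
Reagents that add atoms: none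
Why: Twofold base-induced elimination (methanol, then HCl) with NaNH2 gives the alkyne, which the third equivalent of amide holds as its sodium salt 10 until cold brine protonates it and the low-boiling ynol ether (boiling near 23 °C) is distilled off.

Step 6
Reactants: 8 3-(10-phenyldecyl)cyclobut-2-en-1-one; 11 methoxyacetylene
Product: 16 3-methoxy-5-(10-phenyldecyl)phenol, via vinylketene 12 (not isolated), via 4-vinylcyclobutenone 13 (not isolated), via dienylketene 14 (not isolated), via cyclohexadienone 15 (not isolated)
Conditions: 11 (2.5 equiv, cold toluene solution), toluene, sealed pressure tube under N2, 80 °C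
Reagents that add atoms: none
Why: Danheiser benzannulation: thermal four-electron electrocyclic opening of 8 gives vinylketene 12, whose ketene C=C bond undergoes a [2+2] cycloaddition with the electron-rich alkyne 11 to give 4-vinylcyclobutenone 13, and a second four-electron opening gives dienylketene 14. Ring A is then closed by a thermal disrotatory six-electron electrocyclisation of 14 (ketene carbon C1 onto the terminal methylene C6) to cyclohexadienone 15, which tautomerises to phenol 16, so that all atoms of both partners end up in the product. The closest known reaction type is the thermal aromatic annulation of cyclobutenones with alkoxyalkynes that gives resorcinol monoethers. No stereocentre is created in the product, since the single sp3 centre of 13 is transient and racemic. The selectivity needed is the orientation of the ketene–alkyne [2+2]: the unsubstituted, nucleophilic carbon of 11 bonds to the electrophilic ketene carbonyl carbon (new C1–C2 bond) and the methoxy-bearing carbon to the ketene α-carbon (new C3–C4 bond), which the polarisation of the ynol ether dictates and which places OMe on C3 and the chain on C5. The ring opening of 13 is reversible, so only the dienylketene geometry that is able to cyclise is drained towards the arene.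

Step 7
Reactants: 16 3-methoxy-5-(10-phenyldecyl)phenol
Product: 17 1,3-dimethoxy-5-(10-phenyldecyl)benzene
Conditions: MeI, K2CO3, acetone, reflux
Reagents that add atoms: iodomethane, CI
Why: Williamson ether synthesis in which the phenoxide formed by K2CO3 is methylated by MeI in an SN2 reaction, the molecule offering no other nucleophilic site.

**Compound list**

1 | 1,10-dibromodecane | BrCCCCCCCCCCBr | starting material
2 | phenylmagnesium bromide | Br[Mg]c1ccccc1 | starting material
3 | (10-bromodecyl)benzene | BrCCCCCCCCCCc1ccccc1 | intermediate
4 | 12-phenyldodec-1-yne | C#CCCCCCCCCCCc1ccccc1 | intermediate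
5 | trichloroacetyl chloride | ClC(=O)C(Cl)(Cl)Cl | starting material
6 | dichloroketene | O=C=C(Cl)Cl | intermediate (not isolated)
7 | 4,4-dichloro-3-(10-phenyldecyl)cyclobut-2-en-1-one | O=C1C=C(CCCCCCCCCCc2ccccc2)C1(Cl)Cl | intermediate
8 | 3-(10-phenyldecyl)cyclobut-2-en-1-one | O=C1C=C(CCCCCCCCCCc2ccccc2)C1 | intermediate
9 | chloroacetaldehyde dimethyl acetal (2-chloro-1,1-dimethoxyethane) | COC(CCl)OC | starting material
10 | sodium methoxyacetylide | [Na+].[C-]#COC | intermediate (not isolated)
11 | methoxyacetylene | COC#C | intermediate
12 | 3-(10-phenyldecyl)buta-1,3-dien-1-one (vinylketene) | O=C=CC(=C)CCCCCCCCCCc1ccccc1 | intermediate (not isolated)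
13 | 3-methoxy-4-(12-phenyldodec-1-en-2-yl)cyclobut-2-en-1-one (4-vinylcyclobutenone, racemic) | O=C1C=C(OC)C1C(=C)CCCCCCCCCCc2ccccc2 | intermediate (not isolated)
14 | (3E)-3-methoxy-5-(10-phenyldecyl)hexa-1,3,5-trien-1-one (dienylketene; ketene carbon and vinyl group cis across C3=C4) | O=C=C/C(OC)=C\C(=C)CCCCCCCCCCc1ccccc1 | intermediate (not isolated)
15 | 3-methoxy-5-(10-phenyldecyl)cyclohexa-2,4-dien-1-one | O=C1C=C(OC)C=C(CCCCCCCCCCc2ccccc2)C1 | intermediate (not isolated)
16 | 3-methoxy-5-(10-phenyldecyl)phenol | COc1cc(O)cc(CCCCCCCCCCc2ccccc2)c1 | intermediate
17 | 1,3-dimethoxy-5-(10-phenyldecyl)benzene | COc1cc(CCCCCCCCCCc2ccccc2)cc(OC)c1 | target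

**Step count**

Total: 7 steps. Longest linear sequence: 6 steps (steps 1, 2, 3, 4, 6, 7); step 5 is a one-step side branch that supplies the alkyne.

**Steps most likely to fail and fallbacks**

Step 6 (highest risk). The transient vinylketene may dimerise or acylate the product phenol faster than it adds to the alkyne. The low-boiling ynol ether may also escape or polymerise on heating. The fallback gives up the annulation and joins a ready-made ring A to the chain. It sets out from bromide 3. Purchased 1-bromo-3,5-dimethoxybenzene is converted with Mg turnings in THF into (3,5-dimethoxyphenyl)magnesium bromide F1. F1 is coupled with 3 under Li2CuCl4 catalysis in THF at 0 °C, the same reaction type as step 1. This should give the target directly, so the fallback comes back to the route at compound 17.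

Step 5. The low-boiling alkyne may be lost during distillation, the air-sensitive sodium acetylide may oxidise before the quench, and the ynol ether may polymerise on storage. The fallback avoids making this alkyne and uses purchased ethoxyacetylene (sold as a solution in hexanes) instead. It sets out from cyclobutenone 8. Heating 8 with ethoxyacetylene in toluene in a sealed tube at 80 °C should give 3-ethoxy-5-(10-phenyldecyl)phenol F2 by the same annulation. BBr3 in CH2Cl2 (−78 → 25 °C) then cleaves the ethyl ether to 5-(10-phenyldecyl)benzene-1,3-diol F3. Double O-methylation of F3 with excess MeI and K2CO3 in refluxing acetone comes back to the route at compound 17.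

Step 3. Dichloroketene may polymerise faster than it adds to the unactivated alkyne, and the zinc salts may induce chloride migration or ring cleavage in the adduct. The fallback builds the cyclobutenone by carbonyl addition and transposition, with no ketene cycloaddition. It sets out from bromide 3. Mg turnings in THF give (10-phenyldecyl)magnesium bromide F4. F4 is added at −78 °C to purchased 3-ethoxycyclobut-2-en-1-one; 1,2-addition to this vinylogous ester gives 3-ethoxy-1-(10-phenyldecyl)cyclobut-2-en-1-ol F5. Quenching with dilute aqueous HCl ionises the tertiary allylic alcohol and hydrolyses the enol ether (Stork–Danheiser transposition). This comes back to the route at compound 8 and bypasses steps 2 to 4.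

**Further compounds**

F1 | step 6 | (3,5-dimethoxyphenyl)magnesium bromide | COc1cc(OC)cc([Mg]Br)c1
F2 | step 5 | 3-ethoxy-5-(10-phenyldecyl)phenol | CCOc1cc(O)cc(CCCCCCCCCCc2ccccc2)c1
F3 | step 5 | 5-(10-phenyldecyl)benzene-1,3-diol | Oc1cc(O)cc(CCCCCCCCCCc2ccccc2)c1
F4 | step 3 | (10-phenyldecyl)magnesium bromide | Br[Mg]CCCCCCCCCCc1ccccc1
F5 | step 3 | 3-ethoxy-1-(10-phenyldecyl)cyclobut-2-en-1-ol (racemic) | CCOC1=CC(O)(CCCCCCCCCCc2ccccc2)C1
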